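**Remarks on the chemistry (assumptions).** The substrate of the key step is built by an auxiliary-controlled enolate alkylation. A shorter catalytic annulation through a 3-aryl lactone was not adopted, because its stereocentre would sit alpha to an aryl ester carbonyl and could racemise under base. Non-isolated intermediates are numbered only where they are generated in a separate operation (mixed anhydride, enolate, aryllithium, boronate); short-lived mechanistic species are not numbered.

## Analysis of the target

The target is an isoflavan: a chroman (benzo ring A fused to the dihydropyran ring C, atoms O1, C2, C3, C4, C4a–C8a) carrying a pentasubstituted phenyl ring B at C3. Ring A bears a free hydroxyl at C7 and a methoxy group at C8, next to O1. Ring B bears methoxy groups at C2', C4' and C5' and a free hydroxyl at C3', so C6' is its only unsubstituted carbon. There is one stereocentre, C3, of S configuration (priorities C2 > C1' > C4 > H); it lies between two methylene groups, so no neighbouring stereocentre or heteroatom can relay chirality to it and it must be set by a reagent or an auxiliary. C3 is benzylic but not alpha to a carbonyl in the final skeleton, so it is stable once the chroman exists; only a benzylic carbanion at C3, which could expel the O1 phenoxide by β-elimination, would endanger it. The sensitive groups are the two electron-rich phenols, above all the one on the tetra-oxygenated ring B, which are prone to oxidation in basic, aerobic media. The difficulty lies in the oxygenation pattern rather than the skeleton: six oxygen substituents, two of them free, which by conventional logic call for two custom-made, differentially protected arenes. The plan rests on the fact that both hydroxyl-bearing carbons are the positions of the fully methylated skeleton that an alkyllithium removes most easily: C3'–H lies between the 2'- and 4'-methoxy groups, and C7–H is the only ring-A hydrogen ortho to an oxygen substituent (the 8-methoxy group).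

## Retrosynthetic reasoning

**17 ⇒ 13.** The two phenolic bonds C3'–O and C7–O are cut first, leading back to the tetramethoxy isoflavan 13 and to trimethyl borate 14 as the boron source. These bonds are cut because their carbons coincide with the two preferred metalation sites of 13, so neither hydroxyl ever needs a protecting group and both arenes can be bought with their final methyl ethers in place. Forward, 13 must be metalated twice to the dilithio species 15 without touching H-6', the benzylic positions C3 and C4 or the OCH2 group. 15 must then be borylated to 16, and 16 oxidised under conditions that the electron-rich phenols of 17 tolerate.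

**13 ⇒ 12 ⇒ 11.** The pyran is opened at O1–C2. Cutting here rather than at O1–C8a leaves a phenol and a primary alcohol, the partners of a Mitsunobu etherification, and places the bond formation on a CH2 group, so the adjacent stereocentre C3 cannot be affected. The phenol of 12 is carried as the benzyl ether 11 because the two preceding steps use an enolate and a hydride.

**11 ⇒ 10.** The primary alcohol is taken back to an acyl group bound to a chiral oxazolidinone. This makes C3 the alpha carbon of a carboxylic acid derivative, where a stereocentre can be installed by enolate alkylation. The forward step is a hydride cleavage of the exocyclic imide carbonyl.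

**10 ⇒ 8 + 4.** The C3–C4 bond is cut. Of the three C–C bonds at C3, this is the one whose cleavage gives two halves derived from commodity chemicals: the ring-B arylacetyl imide 8 and the ring-A benzylic bromide 4. Cutting C3–C1' would require an asymmetric alpha-arylation with a hindered, electron-rich aryl halide, and cutting C2–C3 an asymmetric hydroxymethylation. Forward, the sodium enolate 9 of 8 must be alkylated by 4 on one face only; the auxiliary dictates this, and the S configuration of 17 is set here.

**8 ⇒ 5 + 6; 4 ⇒ 3 ⇒ 2 ⇒ 1.** Imide 8 comes from the commercial acid 5 and the auxiliary 6 through the mixed anhydride 7. Bromide 4 comes from o-vanillin 1 by benzylation (2), reduction (3) and bromination.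

## Alternatives that were turned down

**Alternative 1:** one-carbon ring expansion of a benzofuran.
- Disconnection: C3, together with ring B, is excised from the pyran (bonds C2–C3 and C3–C4), leaving 6-(benzyloxy)-7-methoxybenzofuran A2 and the carbene precursor 3-[3-(benzyloxy)-2,4,5-trimethoxyphenyl]-3-chloro-3H-diazirine A3.
- Forward key step: light converts A3 into an arylchlorocarbene, which cyclopropanates the furan double bond of A2. The chlorocyclopropane opens with loss of chloride to the 3-arylbenzopyrylium salt A1.
- For: it is convergent, the ring expansion is compact, and the oxygenation pattern is fixed by the building blocks, so no site-selectivity question arises.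
- Against:
  - A1 is a planar, achiral cation. The only stereocentre must be created afterwards by an enantioselective reduction of a pyrylium or derived chromene bearing an ortho-substituted aryl group, which is an uncertain problem of its own.
  - Both phenols must be carried as benzyl ethers, so A2 and A3 are multi-step, custom arenes.
  - An electron-rich aryl chlorodiazirine is labile, its carbene can attack the electron-rich benzo ring, and A1 is prone to ring-opening by water.
- Comparison: Alternative 1 is stronger in regiochemical certainty of the oxygens. The chosen route offers a stereocentre set by a predictable auxiliary alkylation, no phenol protection and commodity starting materials, and its one uncertain step is the last one.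

**Alternative 2:** three-component coupling on a vinylboron linchpin.
- Disconnection: C3–C1' and C4–C4a, with vinylboronic ester A5 between the ring-B aryllithium A7 and the ring-A aryl triflate A6.
- Forward key step: A7 adds to A5 to give a boron ate complex. The arylpalladium species formed from A6 with a chiral bisphosphine–palladium catalyst triggers a 1,2-shift of the ring-B aryl group from boron to carbon, and reductive elimination forms C4–C4a, giving the secondary boronic ester A4.
- For: it is catalytic and enantioselective, sets the stereocentre and two C–C bonds in one step, and the oxygen positions are unambiguous.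
- Against:
  - A4 lacks C2. A one-carbon homologation of the C–B bond, oxidation, acetal removal, ring closure and double debenzylation follow, about five steps after the key step.
  - A6 and A7 each carry three or four differentiated oxygens and need multi-step preparation.
  - Ortho-substituted partners on both sides are the demanding cases for this coupling, and an electron-rich benzylic boronate is prone to protodeboronation.
- Comparison: Alternative 2 is stronger in catalytic asymmetric induction. The chosen route is stronger in step economy after the stereo-defining step and in starting-material cost, and needs no orthogonal protecting groups.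

**Alternative 3:** organocatalytic annulation of a symmetric resorcinol.
- Disconnection: C4–C4a and O1–C2, back to 2-methoxyresorcinol A9 and the 2-arylacrolein A10.
- Forward key step: A9 adds through carbon to the chiral iminium ion of A10, the resulting enamine is protonated at C3, and hemiacetalisation closes the pyran as lactol A8.
- For: it is the shortest plan on paper. The symmetry of A9 removes any regiochemical issue on ring A, and the C7 hydroxyl needs no protection.
- Against:
  - The stereocentre is set by enantioselective protonation, a weakly organised event.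
  - In A8 the stereocentre sits alpha to a masked aldehyde that carries an aryl group, so it can epimerise through the enol or enamine under the conditions that form it.
  - A10 is polymerisation-prone, the electron-rich A9 can add twice, and ring B still needs its protected C3' oxygen from a custom arene.
  - Lactol deoxygenation and debenzylation follow.
- Comparison: Alternative 3 is stronger in step count. The chosen route forms its stereocentre under auxiliary control in a configurationally locked imide and removes the carbonyl before any basic step.

Key step: step 9

## Route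

Step 1
Reactants: 1 2-hydroxy-3-methoxybenzaldehyde (o-vanillin)
Product: 2 2-(benzyloxy)-3-methoxybenzaldehyde
Conditions: BnBr (1.1 equiv), K2CO3, DMF, rt → 50 °C
Reagents that add atoms: benzyl bromide, BrCc1ccccc1
Why: Williamson etherification of the acidic ortho-formyl phenol; the benzyl ether masks the future O1 during the enolate and hydride steps.

Step 2
Reactants: 2 2-(benzyloxy)-3-methoxybenzaldehyde
Product: 3 [2-(benzyloxy)-3-methoxyphenyl]methanol
Conditions: NaBH4, MeOH, 0 °C
Reagents that add atoms: none
Why: Borohydride reduction of an aryl aldehyde to the benzylic alcohol; both ethers are inert.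

Step 3
Reactants: 3 [2-(benzyloxy)-3-methoxyphenyl]methanol
Product: 4 2-(benzyloxy)-1-(bromomethyl)-3-methoxybenzene
Conditions: PBr3 (0.4 equiv), CH2Cl2, 0 °C; used without storage
Reagents that add atoms: phosphorus tribromide, BrP(Br)Br
Why: The primary benzylic alcohol is converted through its phosphite ester into the bromide by SN2 displacement; at 0 °C the benzyl aryl ether should survive.

Step 4
Reactants: 5 2-(2,4,5-trimethoxyphenyl)acetic acid; 6 (S)-4-benzyloxazolidin-2-one
Product: 8 (S)-4-benzyl-3-[2-(2,4,5-trimethoxyphenyl)acetyl]oxazolidin-2-one, via mixed pivalic anhydride 7 (not isolated)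
Conditions: PivCl, Et3N, THF, −20 °C; then 6, LiCl, −20 °C → rt
Reagents that add atoms: pivaloyl chloride, CC(C)(C)C(=O)Cl (its pivaloyl group is found in intermediate 7 only; nothing of it remains in 8)
Why: N-acylation of the oxazolidinone by a mixed anhydride under lithium chloride/amine activation; the nucleophile attacks the less hindered arylacetyl carbonyl of 7 and no strong base touches the acidic benzylic CH2.

Step 5
Reactants: 8 (S)-4-benzyl-3-[2-(2,4,5-trimethoxyphenyl)acetyl]oxazolidin-2-one; 4 2-(benzyloxy)-1-(bromomethyl)-3-methoxybenzene
Product: 10 (S)-4-benzyl-3-[(S)-3-[2-(benzyloxy)-3-methoxyphenyl]-2-(2,4,5-trimethoxyphenyl)propanoyl]oxazolidin-2-one, via sodium Z-enolate 9 (not isolated)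
Conditions: NaHMDS (1.1 equiv), THF, −78 °C; then 4, −78 → −30 °C
Reagents that add atoms: sodium bis(trimethylsilyl)amide, C[Si](C)(C)[N-][Si](C)(C)C.[Na+] (the sodium of enolate 9 only; nothing of it remains in 10)
Why: Evans oxazolidinone alkylation: the chelated Z-enolate 9 is attacked by the benzylic bromide on the face opposite the C4 benzyl group of the auxiliary, which creates the C3 stereocentre. With the (S)-auxiliary this usual sense of induction corresponds to the S descriptor here, because the aryl group outranks the new CH2Ar substituent. Allylic strain in the product imide should protect the new centre from re-enolisation.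

Step 6
Reactants: 10 (S)-4-benzyl-3-[(S)-3-[2-(benzyloxy)-3-methoxyphenyl]-2-(2,4,5-trimethoxyphenyl)propanoyl]oxazolidin-2-one
Product: 11 (S)-3-[2-(benzyloxy)-3-methoxyphenyl]-2-(2,4,5-trimethoxyphenyl)propan-1-ol
Conditions: LiBH4, MeOH (1 equiv), THF, 0 °C
Reagents that add atoms: none
Why: Reductive removal of the auxiliary by hydride attack at the exocyclic imide carbonyl, through the aldehyde to the primary alcohol; the medium is essentially non-basic, so the alpha-aryl stereocentre should not epimerise, and the auxiliary is recovered.

Step 7
Reactants: 11 (S)-3-[2-(benzyloxy)-3-methoxyphenyl]-2-(2,4,5-trimethoxyphenyl)propan-1-ol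
Product: 12 2-[(S)-3-hydroxy-2-(2,4,5-trimethoxyphenyl)propyl]-6-methoxyphenol
Conditions: H2 (1 atm), 10% Pd/C, EtOAc/EtOH, rt
Reagents that add atoms: none
Why: Hydrogenolysis of the benzyl aryl ether; methyl ethers, arenes and the all-carbon benzylic stereocentre are not affected.

Step 8
Reactants: 12 2-[(S)-3-hydroxy-2-(2,4,5-trimethoxyphenyl)propyl]-6-methoxyphenol
Product: 13 (S)-8-methoxy-3-(2,4,5-trimethoxyphenyl)chroman
Conditions: PPh3, DIAD, THF (dilute), 0 °C → rt
Reagents that add atoms: none
Why: Intramolecular Mitsunobu etherification: the primary alcohol is activated as its oxyphosphonium ion and displaced by the phenoxide in a 6-exo-tet closure that forms O1–C2; the reacting carbon is a CH2 group, so the neighbouring stereocentre is untouched.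

Step 9
Reactants: 13 (S)-8-methoxy-3-(2,4,5-trimethoxyphenyl)chroman; 14 trimethyl borate
Product: 17 (S)-3-(3-hydroxy-2,4,5-trimethoxyphenyl)-8-methoxychroman-7-ol, via C3',C7-dilithio chroman 15 (not isolated), via bis(dimethyl boronate) 16 (not isolated)
Conditions: s-BuLi (3.2 equiv), TMEDA (3.2 equiv), THF, −78 → −40 °C; B(OMe)3 (6 equiv), −78 °C → rt; AcOH, 30% aq H2O2, 0 °C → rt; aq Na2S2O3
Reagents that add atoms: sec-butyllithium, [Li]C(C)CC (the lithium of 15 only); hydrogen peroxide, OO (the two new oxygen atoms of 17)
Why: Directed ortho-metalation, borylation and oxidation is the standard conversion of an anisole C–H into a phenol, run here at two sites at once as in the twofold lithiation of bis(alkoxyaryl) compounds. sec-Butyllithium/TMEDA precoordinates to the methoxy oxygens and removes the nearest ring protons: H-3', which lies between the 2'- and 4'-methoxy groups and is both the most acidic and the best chelated position, and H-7, the only ring-A proton ortho to an oxygen substituent. H-6' should not compete because it has a single methoxy neighbour, is screened by the chromanyl group at C1' and would require a second carbanion on an already lithiated ring; H-5 and H-6 have no directing group. Lateral deprotonation at C4 or C3, which would open the pyran by β-elimination of the O1 phenoxide or erode the stereocentre, is slower than oxygen-directed ring metalation with an alkyllithium/diamine base at low temperature, and the aryllithiums are kept cold so that loss of lithium methoxide to an aryne does not set in. Each aryllithium of 15 adds to trimethyl borate 14 to give the boronate 16; peroxide then adds to boron and the aryl group migrates from boron to oxygen, so that oxygen enters exactly at the former C–Li carbons and C3'–O and C7–O are formed regiospecifically. No ring is closed and no stereocentre is created; C3 is a spectator whose S configuration, set in step 5, is retained. The oxidation is run cold and slightly acidic so that the electron-rich phenols are not exposed to basic peroxide, and the 2,6-dimethoxyaryl boronate is oxidised in the same flask before it can protodeboronate.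

## Compound list

1 | 2-hydroxy-3-methoxybenzaldehyde (o-vanillin) | COc1cccc(C=O)c1O | starting material
2 | 2-(benzyloxy)-3-methoxybenzaldehyde | COc1cccc(C=O)c1OCc1ccccc1 | intermediate
3 | [2-(benzyloxy)-3-methoxyphenyl]methanol | COc1cccc(CO)c1OCc1ccccc1 | intermediate
4 | 2-(benzyloxy)-1-(bromomethyl)-3-methoxybenzene | COc1cccc(CBr)c1OCc1ccccc1 | intermediate
5 | 2-(2,4,5-trimethoxyphenyl)acetic acid | COc1cc(CC(=O)O)c(OC)cc1OC | starting material
6 | (S)-4-benzyloxazolidin-2-one | O=C1N[C@@H](Cc2ccccc2)CO1 | starting material
7 | 2-(2,4,5-trimethoxyphenyl)acetic pivalic anhydride | COc1cc(CC(=O)OC(=O)C(C)(C)C)c(OC)cc1OC | intermediate (not isolated)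
8 | (S)-4-benzyl-3-[2-(2,4,5-trimethoxyphenyl)acetyl]oxazolidin-2-one | COc1cc(CC(=O)N2[C@@H](Cc3ccccc3)COC2=O)c(OC)cc1OC | intermediate
9 | sodium (Z)-enolate of 8 | COc1cc(/C=C(\[O-])N2[C@@H](Cc3ccccc3)COC2=O)c(OC)cc1OC.[Na+] | intermediate (not isolated)
10 | (S)-4-benzyl-3-[(S)-3-[2-(benzyloxy)-3-methoxyphenyl]-2-(2,4,5-trimethoxyphenyl)propanoyl]oxazolidin-2-one | COc1cc([C@@H](C(=O)N2[C@@H](Cc3ccccc3)COC2=O)Cc2cccc(OC)c2OCc2ccccc2)c(OC)cc1OC | intermediate
11 | (S)-3-[2-(benzyloxy)-3-methoxyphenyl]-2-(2,4,5-trimethoxyphenyl)propan-1-ol | COc1cc([C@@H](CO)Cc2cccc(OC)c2OCc2ccccc2)c(OC)cc1OC | intermediate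
12 | 2-[(S)-3-hydroxy-2-(2,4,5-trimethoxyphenyl)propyl]-6-methoxyphenol | COc1cc([C@@H](CO)Cc2cccc(OC)c2O)c(OC)cc1OC | intermediate
13 | (S)-8-methoxy-3-(2,4,5-trimethoxyphenyl)chroman | COc1cc([C@H]2COc3c(cccc3OC)C2)c(OC)cc1OC | intermediate
14 | trimethyl borate | COB(OC)OC | starting material
15 | (S)-7-lithio-3-(3-lithio-2,4,5-trimethoxyphenyl)-8-methoxychroman | COc1cc([C@H]2COc3c(ccc([Li])c3OC)C2)c(OC)c([Li])c1OC | intermediate (not isolated)
16 | dimethyl [(S)-3-[3-(dimethoxyboryl)-2,4,5-trimethoxyphenyl]-8-methoxychroman-7-yl]boronate | COc1cc([C@H]2COc3c(ccc(B(OC)OC)c3OC)C2)c(OC)c(B(OC)OC)c1OC | intermediate (not isolated)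
17 | (S)-3-(3-hydroxy-2,4,5-trimethoxyphenyl)-8-methoxychroman-7-ol | COc1cc([C@H]2COc3c(ccc(O)c3OC)C2)c(OC)c(O)c1OC | target

## Step count and least certain steps

Total step count: 9. Longest linear sequence: 8 (steps 1, 2, 3, 5, 6, 7, 8, 9); the acid branch enters at step 4.

**Step 9 (key step).**
- What may go wrong: metalation at C7, which is activated by one methoxy group only, may lag behind C3', so mono-hydroxylation would accompany the double reaction. Forcing the base could bring in metalation at C6', or lateral deprotonation at C3 followed by β-elimination of the O1 phenoxide (ring opening and loss of the stereocentre). The hindered boronate at C3' may protodeboronate before it is oxidised, and the electron-rich phenols may be over-oxidised. A first adjustment is n-BuLi/TMEDA in diethyl ether at 0 °C.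
- Fallback (change of approach): the C7 oxygen is brought in with the ring-A building block, so that only the single, best-precedented metalation between two methoxy groups is left for the end. It sets out from imide 8 and returns at target 17.
  - 2,4-Dihydroxy-3-methoxybenzaldehyde F1 is dibenzylated to 2,4-bis(benzyloxy)-3-methoxybenzaldehyde F2, reduced to [2,4-bis(benzyloxy)-3-methoxyphenyl]methanol F3 and brominated to 1,3-bis(benzyloxy)-4-(bromomethyl)-2-methoxybenzene F4, as in steps 1–3.
  - Enolate 9, generated from 8 as in step 5, is alkylated with F4 to (S)-4-benzyl-3-[(S)-3-[2,4-bis(benzyloxy)-3-methoxyphenyl]-2-(2,4,5-trimethoxyphenyl)propanoyl]oxazolidin-2-one F5.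
  - Hydride cleavage as in step 6 gives (S)-3-[2,4-bis(benzyloxy)-3-methoxyphenyl]-2-(2,4,5-trimethoxyphenyl)propan-1-ol F6, and hydrogenolysis gives 4-[(S)-3-hydroxy-2-(2,4,5-trimethoxyphenyl)propyl]-2-methoxybenzene-1,3-diol F7.
  - Mitsunobu closure, which can form a six-membered ring only through the hydroxyl ortho to the side chain, gives (S)-8-methoxy-3-(2,4,5-trimethoxyphenyl)chroman-7-ol F8.
  - F8 is treated with n-BuLi/TMEDA (about 2.5 equiv, THF, 0 °C). The first equivalent forms the lithium phenoxide, which makes ring A inert; the second removes H-3'. Borylation with 14 and oxidation as in step 9 should give 17.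

**Step 5.**
- What may go wrong: the stabilised enolate of an arylacetyl imide is a sluggish nucleophile and can fragment through a ketene on warming. Slow alkylation by the ortho-substituted bromide would then mean low conversion, and any equilibration of the product would erode the diastereomeric purity.
- Fallback (catalytic hydrogenation in place of auxiliary alkylation): it sets out from aldehyde 2 and acid 5 and returns at alcohol 11. Perkin condensation of 2 with 5 (Ac2O, Et3N, heat) should give (E)-3-[2-(benzyloxy)-3-methoxyphenyl]-2-(2,4,5-trimethoxyphenyl)prop-2-enoic acid F9. Carboxyl-directed asymmetric hydrogenation with a chiral iridium phosphine–oxazoline catalyst (H2, amine base, MeOH), using the ligand enantiomer that delivers the S acid, would give (S)-3-[2-(benzyloxy)-3-methoxyphenyl]-2-(2,4,5-trimethoxyphenyl)propanoic acid F10. Its enantiomeric purity can be raised by crystallising a salt with a chiral amine, and borane–THF reduction of F10 gives 11.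

**Step 6.**
- What may go wrong: with a hindered alpha-aryl, alpha-benzyl acyl group the hydride may attack the ring carbonyl of the auxiliary (endocyclic cleavage) instead of the exocyclic one, and prolonged reaction could allow epimerisation at C3.
- Fallback (thiolysis, then reduction): it sets out from imide 10 and returns at alcohol 11. Lithium ethanethiolate (EtSH, n-BuLi, THF, 0 °C), a small, weakly basic nucleophile, should cleave the exocyclic acyl group to S-ethyl (S)-3-[2-(benzyloxy)-3-methoxyphenyl]-2-(2,4,5-trimethoxyphenyl)propanethioate F11, which LiAlH4 at low temperature reduces to 11.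

**Step 8.**
- What may go wrong: the phenol is flanked by a methoxy group and the side chain, so ring closure may be slow enough for intermolecular etherification or alkylation of the reduced azodicarboxylate to compete.
- Fallback (Williamson closure in place of redox condensation): it sets out from benzyl ether 11 and returns at chroman 13, replacing steps 7 and 8. Mesylation (MsCl, Et3N) gives (S)-3-[2-(benzyloxy)-3-methoxyphenyl]-2-(2,4,5-trimethoxyphenyl)propyl methanesulfonate F12. Hydrogenolysis gives (S)-3-(2-hydroxy-3-methoxyphenyl)-2-(2,4,5-trimethoxyphenyl)propyl methanesulfonate F13, and K2CO3 in DMF closes the ring to 13.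

## Further compounds

F1 | step 9 | 2,4-dihydroxy-3-methoxybenzaldehyde | COc1c(O)ccc(C=O)c1O
F2 | step 9 | 2,4-bis(benzyloxy)-3-methoxybenzaldehyde | COc1c(OCc2ccccc2)ccc(C=O)c1OCc1ccccc1
F3 | step 9 | [2,4-bis(benzyloxy)-3-methoxyphenyl]methanol | COc1c(OCc2ccccc2)ccc(CO)c1OCc1ccccc1
F4 | step 9 | 1,3-bis(benzyloxy)-4-(bromomethyl)-2-methoxybenzene | COc1c(OCc2ccccc2)ccc(CBr)c1OCc1ccccc1
F5 | step 9 | (S)-4-benzyl-3-[(S)-3-[2,4-bis(benzyloxy)-3-methoxyphenyl]-2-(2,4,5-trimethoxyphenyl)propanoyl]oxazolidin-2-one | COc1cc([C@@H](C(=O)N2[C@@H](Cc3ccccc3)COC2=O)Cc2ccc(OCc3ccccc3)c(OC)c2OCc2ccccc2)c(OC)cc1OC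
F6 | step 9 | (S)-3-[2,4-bis(benzyloxy)-3-methoxyphenyl]-2-(2,4,5-trimethoxyphenyl)propan-1-ol | COc1cc([C@@H](CO)Cc2ccc(OCc3ccccc3)c(OC)c2OCc2ccccc2)c(OC)cc1OC
F7 | step 9 | 4-[(S)-3-hydroxy-2-(2,4,5-trimethoxyphenyl)propyl]-2-methoxybenzene-1,3-diol | COc1cc([C@@H](CO)Cc2ccc(O)c(OC)c2O)c(OC)cc1OC
F8 | step 9 | (S)-8-methoxy-3-(2,4,5-trimethoxyphenyl)chroman-7-ol | COc1cc([C@H]2COc3c(ccc(O)c3OC)C2)c(OC)cc1OC
F9 | step 5 | (E)-3-[2-(benzyloxy)-3-methoxyphenyl]-2-(2,4,5-trimethoxyphenyl)prop-2-enoic acid | OC(=O)/C(=C/c1cccc(OC)c1OCc1ccccc1)c1cc(OC)c(OC)cc1OC
F10 | step 5 | (S)-3-[2-(benzyloxy)-3-methoxyphenyl]-2-(2,4,5-trimethoxyphenyl)propanoic acid | COc1cc([C@@H](C(=O)O)Cc2cccc(OC)c2OCc2ccccc2)c(OC)cc1OC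
F11 | step 6 | S-ethyl (S)-3-[2-(benzyloxy)-3-methoxyphenyl]-2-(2,4,5-trimethoxyphenyl)propanethioate | COc1cc([C@@H](C(=O)SCC)Cc2cccc(OC)c2OCc2ccccc2)c(OC)cc1OC
F12 | step 8 | (S)-3-[2-(benzyloxy)-3-methoxyphenyl]-2-(2,4,5-trimethoxyphenyl)propyl methanesulfonate | COc1cc([C@@H](COS(C)(=O)=O)Cc2cccc(OC)c2OCc2ccccc2)c(OC)cc1OC
F13 | step 8 | (S)-3-(2-hydroxy-3-methoxyphenyl)-2-(2,4,5-trimethoxyphenyl)propyl methanesulfonate | COc1cc([C@@H](COS(C)(=O)=O)Cc2cccc(OC)c2O)c(OC)cc1OC
A1 | alternative 1 | 7-(benzyloxy)-3-[3-(benzyloxy)-2,4,5-trimethoxyphenyl]-8-methoxychromenylium chloride | COc1cc(-c2c[o+]c3c(OC)c(OCc4ccccc4)ccc3c2)c(OC)c(OCc5ccccc5)c1OC.[Cl-]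
A2 | alternative 1 | 6-(benzyloxy)-7-methoxybenzofuran | COc1c(OCc2ccccc2)ccc2ccoc12
A3 | alternative 1 | 3-[3-(benzyloxy)-2,4,5-trimethoxyphenyl]-3-chloro-3H-diazirine | COc1cc(C2(Cl)N=N2)c(OC)c(OCc2ccccc2)c1OC
A4 | alternative 2 | (S)-2-{1-[3-(benzyloxy)-2,4,5-trimethoxyphenyl]-2-[4-(benzyloxy)-3-methoxy-2-(methoxymethoxy)phenyl]ethyl}-4,4,5,5-tetramethyl-1,3,2-dioxaborolane | COc1cc([C@H](Cc2ccc(OCc3ccccc3)c(OC)c2OCOC)B2OC(C)(C)C(C)(C)O2)c(OC)c(OCc4ccccc4)c1OC
A5 | alternative 2 | 4,4,5,5-tetramethyl-2-vinyl-1,3,2-dioxaborolane | C=CB1OC(C)(C)C(C)(C)O1
A6 | alternative 2 | 4-(benzyloxy)-3-methoxy-2-(methoxymethoxy)phenyl trifluoromethanesulfonate | COCOc1c(OC)c(OCc2ccccc2)ccc1OS(=O)(=O)C(F)(F)F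
A7 | alternative 2 | [3-(benzyloxy)-2,4,5-trimethoxyphenyl]lithium | COc1cc([Li])c(OC)c(OCc2ccccc2)c1OC
A8 | alternative 3 | (3S)-3-[3-(benzyloxy)-2,4,5-trimethoxyphenyl]-8-methoxychromane-2,7-diol (anomeric mixture at C2) | COc1cc([C@H]2C(O)Oc3c(ccc(O)c3OC)C2)c(OC)c(OCc4ccccc4)c1OC
A9 | alternative 3 | 2-methoxybenzene-1,3-diol (2-methoxyresorcinol) | COc1c(O)cccc1O
A10 | alternative 3 | 2-[3-(benzyloxy)-2,4,5-trimethoxyphenyl]prop-2-enal | COc1cc(C(=C)C=O)c(OC)c(OCc2ccccc2)c1OC
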